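**Plan**

- Cuts: (a) the ketone C(=O)–C6 bond to the chromene, as a Claisen bond, after the chromene carbocycle is taken back to its 7,8-dihydro-5-oxo form; (b) C3–C4 and C5–C6 of the methylcyclohexene by a Diels–Alder transform (locants: C1 carries the methyl group, C3 ring A, C4 the acyl group, C5 the resorcinol ring); (c) the chalcone Cα=Cβ bond (aldol) and the ring A–dienyl bond (Stille).
- Forward: the ring A iodochalcone is made and coupled to the dienyl unit; an auxiliary-bound cinnamoyl dienophile closes the cyclohexene ring; the C2′ phenol of ring A then takes the acyl carbon into a six-membered aryl lactone (temporary ring); the pyran-fused cyclohexenone from cyclohexane-1,3-dione and prenal is C-acylated by this lactone; DDQ turns the saturated ring into the chromene arene; the allyl ethers come off last.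
- Enabling feature: on the chromene, the hydroxyl-bearing C5 and the acyl-bearing C6 form O–C5=C6–C(=O), which is the enol of a cyclic β-diketone once C7–C8 is saturated, so C6 can react as the only enolizable α-carbon of a ketone. The C2′ oxygen of ring A sits cis to the acyl group, five atoms from the acyl carbon, so it can hold that carbon in a lactone that is acyl donor, protecting group and leaving group at once.
- Stereochemistry: all three centres (3S,4R,5S) are set in the Diels–Alder step by the (S)-4-benzyloxazolidinone auxiliary (face), the endo transition state (C3/C4 cis) and the E-dienophile (C4/C5 trans). Alkene geometries come from the condensations and a syn-hydrostannation. No later step touches a stereocentre.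

Key step: step 13

Remark: the β-diketone formed in the key step is drawn and named as its hydrogen-bonded enol; its tautomers interconvert freely.

**Route**

Step 1
Reactants: 1 2,4-dihydroxyacetophenone
Product: 2 1-(2,4-dihydroxy-3-iodophenyl)ethanone
Conditions: I2, HIO3, EtOH/H2O, 23–40 °C
Reagents that add atoms: iodine ([I][I]); iodic acid (O[I](=O)=O)
Why: Electrophilic aromatic iodination (iodine activated by iodic acid) at C3, the position doubly activated by the two flanking hydroxyl groups, which is where this reagent pair is known to iodinate 2,4-dihydroxyaryl ketones.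

Step 2
Reactants: 2 1-(2,4-dihydroxy-3-iodophenyl)ethanone
Product: 3 1-[4-(allyloxy)-2-hydroxy-3-iodophenyl]ethanone
Conditions: allyl bromide (1.05 equiv), K2CO3, acetone, 56 °C
Reagents that add atoms: allyl bromide (C=CCBr)
Why: Williamson etherification is selective for the C4 hydroxyl because the C2 hydroxyl is held in a hydrogen bond to the acetyl carbonyl and is the weaker nucleophile.

Step 3
Reactants: 4 2,4-dihydroxybenzaldehyde
Product: 5 2,4-bis(allyloxy)benzaldehyde
Conditions: allyl bromide (2.5 equiv), K2CO3, DMF, 60 °C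
Reagents that add atoms: allyl bromide (C=CCBr)
Why: Williamson etherification with excess halide in DMF alkylates both hydroxyl groups, including the hydrogen-bonded one.

Step 4
Reactants: 3 1-[4-(allyloxy)-2-hydroxy-3-iodophenyl]ethanone; 5 2,4-bis(allyloxy)benzaldehyde
Product: 6 (E)-1-[4-(allyloxy)-2-hydroxy-3-iodophenyl]-3-[2,4-bis(allyloxy)phenyl]prop-2-en-1-one
Conditions: KOH, EtOH/H2O, 23 °C; then dilute HCl
Reagents that add atoms: none
Why: Claisen–Schmidt condensation (aldol addition of the acetophenone enolate to the non-enolizable aldehyde and E1cB dehydration) gives the E-enone; the free 2′-hydroxyl is tolerated as its phenoxide and allyl ethers are stable to hydroxide.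

Step 5
Reactants: 6 (E)-1-[4-(allyloxy)-2-hydroxy-3-iodophenyl]-3-[2,4-bis(allyloxy)phenyl]prop-2-en-1-one
Product: 7 (E)-1-[4-(allyloxy)-2-(tert-butyldimethylsilyloxy)-3-iodophenyl]-3-[2,4-bis(allyloxy)phenyl]prop-2-en-1-one
Conditions: tert-butyldimethylsilyl triflate, 2,6-lutidine, CH2Cl2, 0 → 23 °C
Reagents that add atoms: tert-butyldimethylsilyl triflate (CC(C)(C)[Si](C)(C)OS(=O)(=O)C(F)(F)F)
Why: Silyl triflate O-silylation reaches the hindered, hydrogen-bonded phenol; the silyl ether keeps the 2′-hydroxy ketone from chelating the Lewis acid in step 11 (which would turn the chalcone of the diene into a dienophile) and is the one group that fluoride removes in step 12.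

Step 6
Reactants: 8 2-methylbut-1-en-3-yne
Product: 9 (E)-tributyl(3-methylbuta-1,3-dien-1-yl)stannane
Conditions: Bu3SnH, Pd2(dba)3 (cat.), Cy3P·HBF4 (cat.), i-Pr2NEt (cat.), CH2Cl2, 0 °C
Reagents that add atoms: tributyltin hydride (CCCC[SnH](CCCC)CCCC)
Why: Palladium-catalysed hydrostannation is a syn addition and the bulky phosphine directs tin to the terminal alkyne carbon, so the E-dienylstannane should form while the 1,1-disubstituted alkene is left alone.

Step 7
Reactants: 7 (E)-1-[4-(allyloxy)-2-(tert-butyldimethylsilyloxy)-3-iodophenyl]-3-[2,4-bis(allyloxy)phenyl]prop-2-en-1-one; 9 (E)-tributyl(3-methylbuta-1,3-dien-1-yl)stannane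
Product: 10 (E)-1-{4-(allyloxy)-2-(tert-butyldimethylsilyloxy)-3-[(E)-3-methylbuta-1,3-dien-1-yl]phenyl}-3-[2,4-bis(allyloxy)phenyl]prop-2-en-1-one
Conditions: Pd2(dba)3 (cat.), AsPh3, DMF, 50 °C
Reagents that add atoms: none
Why: Stille coupling under neutral, base-free conditions spares the aryl silyl ether; the E geometry of the stannane is transferred with retention, and oxidative addition to the aryl iodide should outrun ionization of the allyl aryl ethers at this temperature.

Step 8
Reactants: 5 2,4-bis(allyloxy)benzaldehyde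
Product: 11 (E)-3-[2,4-bis(allyloxy)phenyl]acrylic acid
Conditions: malonic acid, pyridine, piperidine (cat.), 90 °C
Reagents that add atoms: malonic acid (OC(=O)CC(O)=O)
Why: Knoevenagel–Doebner condensation; decarboxylation of the arylidene malonic acid gives the E-cinnamic acid, and 90 °C is well below the temperature of the aromatic Claisen rearrangement of the allyl ethers.

Step 9
Reactants: 11 (E)-3-[2,4-bis(allyloxy)phenyl]acrylic acid; 12 (S)-4-benzyloxazolidin-2-one
Product: 14 (S)-4-benzyl-3-[(E)-3-(2,4-bis(allyloxy)phenyl)acryloyl]oxazolidin-2-one, via mixed pivalic anhydride 13 (not isolated)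
Conditions: pivaloyl chloride, Et3N, THF, −20 °C; then 12, LiCl, 23 °C
Reagents that add atoms: none
Why: N-acylation of the oxazolidinone through the mixed pivalic anhydride, which the LiCl-activated oxazolidinone attacks at the less hindered cinnamoyl carbonyl; the alkene geometry is untouched.

Step 10
Reactants: 15 cyclohexane-1,3-dione; 16 3-methylbut-2-enal
Product: 17 2,2-dimethyl-7,8-dihydro-2H-chromen-5(6H)-one
Conditions: ethylenediammonium diacetate (cat.), MeOH, 23 → 50 °C
Reagents that add atoms: none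
Why: Knoevenagel condensation at C2 of the dione gives a 1-oxatriene that closes by oxa-6π-electrocyclization to the 2H-pyran (formal [3+3] annulation), so the pyran ring and the future C5 oxygen are placed without any regiochemical question.

Step 11
Reactants: 10 (E)-1-{4-(allyloxy)-2-(tert-butyldimethylsilyloxy)-3-[(E)-3-methylbuta-1,3-dien-1-yl]phenyl}-3-[2,4-bis(allyloxy)phenyl]prop-2-en-1-one; 14 (S)-4-benzyl-3-[(E)-3-(2,4-bis(allyloxy)phenyl)acryloyl]oxazolidin-2-one
Product: 18 (S)-4-benzyl-3-{[(1R,2S,6S)-2-{6-(allyloxy)-3-[(E)-3-(2,4-bis(allyloxy)phenyl)acryloyl]-2-(tert-butyldimethylsilyloxy)phenyl}-6-[2,4-bis(allyloxy)phenyl]-4-methylcyclohex-3-en-1-yl]carbonyl}oxazolidin-2-one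
Conditions: Me2AlCl (3 equiv), CH2Cl2, −78 → −30 °C; then dilute HCl
Reagents that add atoms: none
Why: Auxiliary-controlled Lewis acid-promoted Diels–Alder reaction: the aluminium-chelated s-cis enoyl imide is attacked on the face opposite the benzyl group (C4 becomes R and, through the E-alkene, C5 becomes S), the endo transition state places the ring A aryl group on C3 cis to the acyl group (3S), and both diene substituents direct the aryl-bearing terminus to the α-carbon.

Step 12
Reactants: 18 (S)-4-benzyl-3-{[(1R,2S,6S)-2-{6-(allyloxy)-3-[(E)-3-(2,4-bis(allyloxy)phenyl)acryloyl]-2-(tert-butyldimethylsilyloxy)phenyl}-6-[2,4-bis(allyloxy)phenyl]-4-methylcyclohex-3-en-1-yl]carbonyl}oxazolidin-2-one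
Product: 20 (6aR,7S,10aS)-1-(allyloxy)-4-[(E)-3-(2,4-bis(allyloxy)phenyl)acryloyl]-7-[2,4-bis(allyloxy)phenyl]-9-methyl-6a,7,8,10a-tetrahydro-6H-benzo[c]chromen-6-one, via free phenol imide 19 (not isolated)
Conditions: tetrabutylammonium fluoride, AcOH, THF, 0 °C; then Et3N, 40 °C
Reagents that add atoms: none
Why: Fluoride cleaves the carbonyl-activated aryl silyl ether and the freed C2′ phenol, held cis to the imide on the neighbouring ring carbon, displaces the oxazolidinone by intramolecular acyl substitution, which closes the six-membered aryl lactone, releases the auxiliary and leaves C3, C4 and C5 untouched.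

Step 13
Reactants: 17 2,2-dimethyl-7,8-dihydro-2H-chromen-5(6H)-one; 20 (6aR,7S,10aS)-1-(allyloxy)-4-[(E)-3-(2,4-bis(allyloxy)phenyl)acryloyl]-7-[2,4-bis(allyloxy)phenyl]-9-methyl-6a,7,8,10a-tetrahydro-6H-benzo[c]chromen-6-one
Product: 22 [(1R,2S,6S)-2-{6-(allyloxy)-3-[(E)-3-(2,4-bis(allyloxy)phenyl)acryloyl]-2-hydroxyphenyl}-6-[2,4-bis(allyloxy)phenyl]-4-methylcyclohex-3-en-1-yl](5-hydroxy-2,2-dimethyl-7,8-dihydro-2H-chromen-6-yl)methanone, via lithium enolate 21 (not isolated)
Conditions: LiN(i-Pr)2 (2.2 equiv), 17 (2.3 equiv), THF, −78 °C; then 20, −78 → −40 °C; then AcOH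
Reagents that add atoms: none
Why: The kinetic lithium enolate 21 (deprotonation at C6, the α′-carbon of the vinylogous ester) adds through C6 to the lactone carbonyl of 20 and the tetrahedral intermediate collapses with loss of the ring A phenoxide, a good leaving group because it is ortho to the chalcone carbonyl; the second equivalent of enolate deprotonates the β-diketone formed, which makes this crossed Claisen condensation irreversible. The closest known reaction type is the C-acylation of ketone lithium enolates by aryl esters and lactones, and in particular the acylation of this pyran-fused cyclohexenone enolate followed by dehydrogenation to a 5-hydroxy-6-acylchromene. The step closes no ring (it opens the temporary lactone ring) and creates no stereocentre; C4 keeps its configuration because the nucleophile attacks the carbonyl carbon and the product is at once stored as its diketonate, in which C4–H is no longer acidic. The selectivities needed are C6- over C8-enolization (kinetic deprotonation at −78 °C), C- over O-acylation (lithium enolate with an ester-type acyl donor), acyl substitution over deprotonation at C4 (the lactone ties ring A back so that the carbonyl is exposed, while C4–H is tertiary and flanked by two aryl-bearing carbons), and lactone over chalcone (an activated aryl ester against an enone whose β-carbon is deactivated by the 2,4-dialkoxyaryl group and whose carbonyl becomes a phenoxide-conjugated ketone as soon as the ring opens). The position of the acyl group on the future arene is fixed by construction, since C6 is the only enolizable α-carbon of 17 and the pyran ring is already in place, which an electrophilic acylation of the acid-sensitive chromene could not guarantee.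

Step 14
Reactants: 22 [(1R,2S,6S)-2-{6-(allyloxy)-3-[(E)-3-(2,4-bis(allyloxy)phenyl)acryloyl]-2-hydroxyphenyl}-6-[2,4-bis(allyloxy)phenyl]-4-methylcyclohex-3-en-1-yl](5-hydroxy-2,2-dimethyl-7,8-dihydro-2H-chromen-6-yl)methanone
Product: 23 [(1R,2S,6S)-2-{6-(allyloxy)-3-[(E)-3-(2,4-bis(allyloxy)phenyl)acryloyl]-2-hydroxyphenyl}-6-[2,4-bis(allyloxy)phenyl]-4-methylcyclohex-3-en-1-yl](5-hydroxy-2,2-dimethyl-2H-chromen-6-yl)methanone
Conditions: DDQ (1.1 equiv), 1,4-dioxane, 23 °C
Reagents that add atoms: none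
Why: Quinone dehydrogenation of a 2-acylcyclohexenone enol: hydride abstraction from C8 of the electron-rich pyran dienol, loss of the C7 proton and tautomerization give the ortho-hydroxyaryl ketone, with aromatization as the driving force and the hydrogen-bonded ring A phenol and the aryl allyl ethers expected to be inert at room temperature.

Step 15
Reactants: 23 [(1R,2S,6S)-2-{6-(allyloxy)-3-[(E)-3-(2,4-bis(allyloxy)phenyl)acryloyl]-2-hydroxyphenyl}-6-[2,4-bis(allyloxy)phenyl]-4-methylcyclohex-3-en-1-yl](5-hydroxy-2,2-dimethyl-2H-chromen-6-yl)methanone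
Product: 24 (E)-1-{3-[(1S,5S,6R)-5-(2,4-dihydroxyphenyl)-6-(5-hydroxy-2,2-dimethyl-2H-chromene-6-carbonyl)-3-methylcyclohex-2-en-1-yl]-2,4-dihydroxyphenyl}-3-(2,4-dihydroxyphenyl)prop-2-en-1-one (CNP0115975.1)
Conditions: Pd(PPh3)4 (cat.), morpholine, THF, 23 °C
Reagents that add atoms: none
Why: Palladium-catalysed allyl transfer from the five aryl allyl ethers to morpholine through π-allylpalladium intermediates is neutral and non-acidic, so the chromene, the enone and the C4 α-stereocentre should survive and the acid-induced ketalization known for this cis,trans adduct type is avoided.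

**Compound list**

1 | 2,4-dihydroxyacetophenone | CC(=O)c1ccc(O)cc1O | starting material
2 | 1-(2,4-dihydroxy-3-iodophenyl)ethanone | CC(=O)c1ccc(O)c(I)c1O | intermediate
3 | 1-[4-(allyloxy)-2-hydroxy-3-iodophenyl]ethanone | CC(=O)c1ccc(OCC=C)c(I)c1O | intermediate
4 | 2,4-dihydroxybenzaldehyde | O=Cc1ccc(O)cc1O | starting material
5 | 2,4-bis(allyloxy)benzaldehyde | O=Cc1ccc(OCC=C)cc1OCC=C | intermediate
6 | (E)-1-[4-(allyloxy)-2-hydroxy-3-iodophenyl]-3-[2,4-bis(allyloxy)phenyl]prop-2-en-1-one | O=C(/C=C/c1ccc(OCC=C)cc1OCC=C)c1ccc(OCC=C)c(I)c1O | intermediate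
7 | (E)-1-[4-(allyloxy)-2-(tert-butyldimethylsilyloxy)-3-iodophenyl]-3-[2,4-bis(allyloxy)phenyl]prop-2-en-1-one | O=C(/C=C/c1ccc(OCC=C)cc1OCC=C)c1ccc(OCC=C)c(I)c1O[Si](C)(C)C(C)(C)C | intermediate
8 | 2-methylbut-1-en-3-yne | C=C(C)C#C | starting material
9 | (E)-tributyl(3-methylbuta-1,3-dien-1-yl)stannane | CCCC[Sn](CCCC)(CCCC)/C=C/C(C)=C | intermediate
10 | (E)-1-{4-(allyloxy)-2-(tert-butyldimethylsilyloxy)-3-[(E)-3-methylbuta-1,3-dien-1-yl]phenyl}-3-[2,4-bis(allyloxy)phenyl]prop-2-en-1-one | O=C(/C=C/c1ccc(OCC=C)cc1OCC=C)c1ccc(OCC=C)c(/C=C/C(C)=C)c1O[Si](C)(C)C(C)(C)C | intermediate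
11 | (E)-3-[2,4-bis(allyloxy)phenyl]acrylic acid | OC(=O)/C=C/c1ccc(OCC=C)cc1OCC=C | intermediate
12 | (S)-4-benzyloxazolidin-2-one | O=C1OC[C@H](Cc2ccccc2)N1 | starting material
13 | (E)-3-[2,4-bis(allyloxy)phenyl]acrylic pivalic anhydride | CC(C)(C)C(=O)OC(=O)/C=C/c1ccc(OCC=C)cc1OCC=C | intermediate
14 | (S)-4-benzyl-3-[(E)-3-(2,4-bis(allyloxy)phenyl)acryloyl]oxazolidin-2-one | O=C(/C=C/c1ccc(OCC=C)cc1OCC=C)N1[C@@H](Cc2ccccc2)COC1=O | intermediate
15 | cyclohexane-1,3-dione | O=C1CCCC(=O)C1 | starting material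
16 | 3-methylbut-2-enal | CC(C)=CC=O | starting material
17 | 2,2-dimethyl-7,8-dihydro-2H-chromen-5(6H)-one | O=C1CCCC2=C1C=CC(C)(C)O2 | intermediate
18 | (S)-4-benzyl-3-{[(1R,2S,6S)-2-{6-(allyloxy)-3-[(E)-3-(2,4-bis(allyloxy)phenyl)acryloyl]-2-(tert-butyldimethylsilyloxy)phenyl}-6-[2,4-bis(allyloxy)phenyl]-4-methylcyclohex-3-en-1-yl]carbonyl}oxazolidin-2-one | CC1=C[C@H](c2c(OCC=C)ccc(C(=O)/C=C/c3ccc(OCC=C)cc3OCC=C)c2O[Si](C)(C)C(C)(C)C)[C@H](C(=O)N2[C@@H](Cc3ccccc3)COC2=O)[C@@H](c2ccc(OCC=C)cc2OCC=C)C1 | intermediate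
19 | (S)-4-benzyl-3-{[(1R,2S,6S)-2-{6-(allyloxy)-3-[(E)-3-(2,4-bis(allyloxy)phenyl)acryloyl]-2-hydroxyphenyl}-6-[2,4-bis(allyloxy)phenyl]-4-methylcyclohex-3-en-1-yl]carbonyl}oxazolidin-2-one | CC1=C[C@H](c2c(OCC=C)ccc(C(=O)/C=C/c3ccc(OCC=C)cc3OCC=C)c2O)[C@H](C(=O)N2[C@@H](Cc3ccccc3)COC2=O)[C@@H](c2ccc(OCC=C)cc2OCC=C)C1 | intermediate
20 | (6aR,7S,10aS)-1-(allyloxy)-4-[(E)-3-(2,4-bis(allyloxy)phenyl)acryloyl]-7-[2,4-bis(allyloxy)phenyl]-9-methyl-6a,7,8,10a-tetrahydro-6H-benzo[c]chromen-6-one (cis-fused lactone) | CC1=C[C@@H]2c3c(OCC=C)ccc(C(=O)/C=C/c4ccc(OCC=C)cc4OCC=C)c3OC(=O)[C@@H]2[C@@H](c5ccc(OCC=C)cc5OCC=C)C1 | intermediate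
21 | lithium 2,2-dimethyl-7,8-dihydro-2H-chromen-5-olate | [Li+].[O-]C1=CCCC2=C1C=CC(C)(C)O2 | intermediate
22 | [(1R,2S,6S)-2-{6-(allyloxy)-3-[(E)-3-(2,4-bis(allyloxy)phenyl)acryloyl]-2-hydroxyphenyl}-6-[2,4-bis(allyloxy)phenyl]-4-methylcyclohex-3-en-1-yl](5-hydroxy-2,2-dimethyl-7,8-dihydro-2H-chromen-6-yl)methanone (enol form of the β-diketone) | CC1=C[C@H](c2c(OCC=C)ccc(C(=O)/C=C/c3ccc(OCC=C)cc3OCC=C)c2O)[C@H](C(=O)C2=C(O)C3=C(CC2)OC(C)(C)C=C3)[C@@H](c2ccc(OCC=C)cc2OCC=C)C1 | intermediate
23 | [(1R,2S,6S)-2-{6-(allyloxy)-3-[(E)-3-(2,4-bis(allyloxy)phenyl)acryloyl]-2-hydroxyphenyl}-6-[2,4-bis(allyloxy)phenyl]-4-methylcyclohex-3-en-1-yl](5-hydroxy-2,2-dimethyl-2H-chromen-6-yl)methanone | CC1=C[C@H](c2c(OCC=C)ccc(C(=O)/C=C/c3ccc(OCC=C)cc3OCC=C)c2O)[C@H](C(=O)c2ccc3c(c2O)C=CC(C)(C)O3)[C@@H](c2ccc(OCC=C)cc2OCC=C)C1 | intermediate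
24 | (E)-1-{3-[(1S,5S,6R)-5-(2,4-dihydroxyphenyl)-6-(5-hydroxy-2,2-dimethyl-2H-chromene-6-carbonyl)-3-methylcyclohex-2-en-1-yl]-2,4-dihydroxyphenyl}-3-(2,4-dihydroxyphenyl)prop-2-en-1-one | CC1=C[C@H](c2c(O)ccc(C(=O)/C=C/c3ccc(O)cc3O)c2O)[C@H](C(=O)c2ccc3c(c2O)C=CC(C)(C)O3)[C@@H](c2ccc(O)cc2O)C1 | target

**Totals and risks**

Total step count: 15. Longest linear sequence: 10 steps (steps 1, 2, 4, 5, 7, 11, 12, 13, 14, 15).

Step 11 (Diels–Alder). The electron-rich β-aryl enoyl imide may react too slowly, so that the Lewis acid instead ionizes or polymerizes the aryl diene or attacks the protecting groups; a stepwise cationic path would also erode endo and facial selectivity. The fallback gives up auxiliary control for a tethered, Lewis-acid-free cycloaddition; it sets out from 6, 11 and 9 and returns at 20. Carbodiimide esterification of the free phenol of 6 with acid 11 (EDC·HCl, DMAP, CH2Cl2) should give 3-(allyloxy)-6-[(E)-3-(2,4-bis(allyloxy)phenyl)acryloyl]-2-iodophenyl (E)-3-[2,4-bis(allyloxy)phenyl]acrylate F1. Stille coupling with 9 under the conditions of step 7 should give the triene ester F2. Heating F2 (toluene, 120 °C) should bring about an intramolecular Diels–Alder reaction. The planar aryl ester tether holds diene and dienophile on the same face, so the cis-fused lactone with the aryl group trans is expected, as a racemate of 20 and the mirror-image lactone F3. Preparative chromatography on a chiral stationary phase then delivers 20.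

Step 13 (key step). Conjugate addition of the enolate to the chalcone, or deprotonation of the lactone at C4 (epimerization, ketene formation), may compete with acyl substitution. The fallback joins the same bond with a non-basic aryl nucleophile on the aromatic chromene; it sets out from 18 and 17 and returns at 23. Thiolysis of imide 18 (EtSLi, THF, 0 °C) should give the S-ethyl thioester F4 and free the auxiliary. Dehydrogenation of 17 (DDQ, 1,4-dioxane, 100 °C) should give 2,2-dimethyl-2H-chromen-5-ol F5, which is protected (2-(trimethylsilyl)ethoxymethyl chloride, i-Pr2NEt) as the acetal-type ether F6. Directed ortho-lithiation at C6 (n-BuLi, TMEDA, THF, 0 °C) and transmetalation with ZnCl2 should give the arylzinc chloride F7. Fukuyama coupling of F4 with F7 (PdCl2(PPh3)2 cat., THF/toluene, 23 °C), which tolerates enones, should give the protected ketone F8. Tetrabutylammonium fluoride (THF, 40 °C) should remove both silicon-based groups and give 23.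

Step 14 (aromatization). DDQ may abstract hydride from the allylic-benzylic C3–H or the benzylic C5–H, or oxidize the electron-rich aryl ethers, instead of dehydrogenating the diketone ring. The fallback replaces hydride abstraction by sulfenylation and sulfoxide elimination; it sets out from 22 and returns at 23. Sulfenylation of the diketone carbon (N-(phenylthio)succinimide, Et3N, CH2Cl2) should give the 6-(phenylsulfanyl) diketone F9. Oxidation at sulfur (mCPBA, CH2Cl2, −78 °C) should give the sulfoxide F10, which on warming to 40 °C should undergo syn-elimination towards C7 and tautomerize to 23.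

**Further compounds**

F1 | step 11 | 3-(allyloxy)-6-[(E)-3-(2,4-bis(allyloxy)phenyl)acryloyl]-2-iodophenyl (E)-3-[2,4-bis(allyloxy)phenyl]acrylate | O=C(/C=C/c1ccc(OCC=C)cc1OCC=C)c1ccc(OCC=C)c(I)c1OC(=O)/C=C/c1ccc(OCC=C)cc1OCC=C
F2 | step 11 | 3-(allyloxy)-6-[(E)-3-(2,4-bis(allyloxy)phenyl)acryloyl]-2-[(E)-3-methylbuta-1,3-dien-1-yl]phenyl (E)-3-[2,4-bis(allyloxy)phenyl]acrylate | O=C(/C=C/c1ccc(OCC=C)cc1OCC=C)c1ccc(OCC=C)c(/C=C/C(C)=C)c1OC(=O)/C=C/c1ccc(OCC=C)cc1OCC=C
F3 | step 11 | (6aS,7R,10aR)-1-(allyloxy)-4-[(E)-3-(2,4-bis(allyloxy)phenyl)acryloyl]-7-[2,4-bis(allyloxy)phenyl]-9-methyl-6a,7,8,10a-tetrahydro-6H-benzo[c]chromen-6-one (mirror image of 20) | CC1=C[C@H]2c3c(OCC=C)ccc(C(=O)/C=C/c4ccc(OCC=C)cc4OCC=C)c3OC(=O)[C@H]2[C@H](c5ccc(OCC=C)cc5OCC=C)C1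
F4 | step 13 | S-ethyl (1R,2S,6S)-2-{6-(allyloxy)-3-[(E)-3-(2,4-bis(allyloxy)phenyl)acryloyl]-2-(tert-butyldimethylsilyloxy)phenyl}-6-[2,4-bis(allyloxy)phenyl]-4-methylcyclohex-3-ene-1-carbothioate | CC1=C[C@H](c2c(OCC=C)ccc(C(=O)/C=C/c3ccc(OCC=C)cc3OCC=C)c2O[Si](C)(C)C(C)(C)C)[C@H](C(=O)SCC)[C@@H](c2ccc(OCC=C)cc2OCC=C)C1
F5 | step 13 | 2,2-dimethyl-2H-chromen-5-ol | CC1(C)C=Cc2c(O)cccc2O1
F6 | step 13 | 2,2-dimethyl-5-{[2-(trimethylsilyl)ethoxy]methoxy}-2H-chromene | CC1(C)C=Cc2c(OCOCC[Si](C)(C)C)cccc2O1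
F7 | step 13 | (2,2-dimethyl-5-{[2-(trimethylsilyl)ethoxy]methoxy}-2H-chromen-6-yl)zinc chloride | CC1(C)C=Cc2c(OCOCC[Si](C)(C)C)c([Zn]Cl)ccc2O1
F8 | step 13 | [(1R,2S,6S)-2-{6-(allyloxy)-3-[(E)-3-(2,4-bis(allyloxy)phenyl)acryloyl]-2-(tert-butyldimethylsilyloxy)phenyl}-6-[2,4-bis(allyloxy)phenyl]-4-methylcyclohex-3-en-1-yl](2,2-dimethyl-5-{[2-(trimethylsilyl)ethoxy]methoxy}-2H-chromen-6-yl)methanone | CC1=C[C@H](c2c(OCC=C)ccc(C(=O)/C=C/c3ccc(OCC=C)cc3OCC=C)c2O[Si](C)(C)C(C)(C)C)[C@H](C(=O)c2ccc3c(c2OCOCC[Si](C)(C)C)C=CC(C)(C)O3)[C@@H](c2ccc(OCC=C)cc2OCC=C)C1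
F9 | step 14 | [(1R,2S,6S)-2-{6-(allyloxy)-3-[(E)-3-(2,4-bis(allyloxy)phenyl)acryloyl]-2-hydroxyphenyl}-6-[2,4-bis(allyloxy)phenyl]-4-methylcyclohex-3-en-1-yl][2,2-dimethyl-5-oxo-6-(phenylsulfanyl)-5,6,7,8-tetrahydro-2H-chromen-6-yl]methanone (mixture at C6 of the chromenone) | CC1=C[C@H](c2c(OCC=C)ccc(C(=O)/C=C/c3ccc(OCC=C)cc3OCC=C)c2O)[C@H](C(=O)C2(Sc3ccccc3)CCC3=C(C=CC(C)(C)O3)C2=O)[C@@H](c2ccc(OCC=C)cc2OCC=C)C1
F10 | step 14 | [(1R,2S,6S)-2-{6-(allyloxy)-3-[(E)-3-(2,4-bis(allyloxy)phenyl)acryloyl]-2-hydroxyphenyl}-6-[2,4-bis(allyloxy)phenyl]-4-methylcyclohex-3-en-1-yl][2,2-dimethyl-5-oxo-6-(phenylsulfinyl)-5,6,7,8-tetrahydro-2H-chromen-6-yl]methanone (mixture at C6 and at sulfur) | CC1=C[C@H](c2c(OCC=C)ccc(C(=O)/C=C/c3ccc(OCC=C)cc3OCC=C)c2O)[C@H](C(=O)C2(S(=O)c3ccccc3)CCC3=C(C=CC(C)(C)O3)C2=O)[C@@H](c2ccc(OCC=C)cc2OCC=C)C1
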